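**Strategy**

The route rests on opening the dimethylpyran of ring B at its O–C2'' bond and removing the C3' oxygen, which leads back to a 4'-hydroxyphenyl ring with a prenyl group on the neighbouring carbon. The key step exploits the arrangement in ring B of the target, where the free C3' hydroxyl flanks the pyran oxygen on C4' and the pyran is fused across C4'–C5': ortho-oxygenation of the prenylphenol to an ortho-quinone, a base-mediated proton shift and an oxa-6π ring closure install the hydroxyl and the pyran in one operation. The precursor is isowighteone (3'-prenylgenistein) as its 7-O-methoxymethyl ether, reached from genistein by a Claisen rearrangement.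

Key step: step 5

Remark on locants: ring B of 8 is numbered with the prenyl group on C3'; once the pyran is closed the ring is renumbered, so C5' of 8 (the carbon that is oxygenated) is C3' of 11 and 12, and C3' of 8 is C5' of 11 and 12.

**Route**

Step 1
Reactants: 1 genistein; 2 chloromethyl methyl ether
Product: 3 genistein 7-O-methoxymethyl ether
Conditions: K2CO3 (1.1 equiv), MOMCl (1.05 equiv), acetone, 0 °C to rt
Reagents that add atoms: none
Why: Williamson-type O-alkylation under limiting base should cap only the 7-hydroxyl, which is a vinylogous carboxylic acid through the C4 carbonyl and the most acidic of the three, whereas the 5-hydroxyl is locked in a hydrogen bond to that carbonyl and the 4'-hydroxyl is an ordinary phenol.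

Step 2
Reactants: 3 genistein 7-O-methoxymethyl ether; 4 3-chloro-3-methylbut-1-yne
Product: 5 genistein 4'-O-(2-methylbut-3-yn-2-yl) 7-O-methoxymethyl ether
Conditions: 4 (1.5 equiv), DBU (1.5 equiv), CuCl2·2H2O (1 mol %), MeCN–DMF, 0 °C to rt
Reagents that add atoms: none
Why: Copper-catalysed propargylic substitution of the tertiary chloride by a phenoxide should occur at O4' only, because O7 is capped and the chelated 5-hydroxyl is neither nucleophilic nor accessible to a tertiary electrophile.

Step 3
Reactants: 5 genistein 4'-O-(2-methylbut-3-yn-2-yl) 7-O-methoxymethyl ether
Product: 6 genistein 4'-O-(2-methylbut-3-en-2-yl) 7-O-methoxymethyl ether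
Conditions: H2 (1 atm), Pd/CaCO3 poisoned with Pb(OAc)2, quinoline, EtOAc, rt
Reagents that add atoms: none
Why: Lindlar semihydrogenation should stop after one equivalent of H2 because the poisoned palladium surface binds the terminal alkyne far more strongly than the alkene, and it leaves the chromone C2=C3 bond, the aryl ethers and the acetal untouched.

Step 4
Reactants: 6 genistein 4'-O-(2-methylbut-3-en-2-yl) 7-O-methoxymethyl ether
Product: 8 isowighteone 7-O-methoxymethyl ether, via ortho-dienone 7 (not isolated)
Conditions: PhNEt2, 130 °C, argon
Reagents that add atoms: none
Why: Aromatic Claisen rearrangement, a [3,3]-sigmatropic shift with allylic transposition, should turn the tertiary ether into the linear 3-methylbut-2-enyl group on an ortho carbon of ring B (the two ortho carbons are equivalent), after which dienone 7 re-aromatises by tautomerisation and its transient racemic stereocentre disappears.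

Step 5
Reactants: 8 isowighteone 7-O-methoxymethyl ether
Product: 11 semilicoisoflavone B 7-O-methoxymethyl ether, via ortho-quinone 9 (not isolated), via vinyl ortho-quinone methide 10 (not isolated)
Conditions: IBX (1.05 equiv), DMF, 0 °C to rt, dark; then Et3N (3 equiv), argon, rt to 40 °C
Reagents that add atoms: 2-iodoxybenzoic acid (IBX), O=C1OI(=O)(O)c2ccccc12
Why: The 4'-phenol should exchange onto pentavalent iodine, which passes oxygen intramolecularly to C5' (locants of 8), and the resulting trivalent iodine catecholate collapses to ortho-quinone 9 and 2-iodobenzoic acid, as in the known IBX ortho-oxygenation of phenols. Triethylamine then removes a prenyl CH2 proton, which is doubly vinylogous to the C5' carbonyl, and reprotonation on that oxygen gives the vinyl ortho-quinone methide 10; the closest known reaction type is the amine-promoted isomerisation of prenylated para-quinones to chromenols. The C4' carbonyl, the exocyclic alkene on C3' and the dimethyl-substituted alkene of 10 form a 1-oxatriene that closes the six-membered pyran by a thermal disrotatory oxa-6π electrocyclisation, making the O–C2'' bond (pyran numbering) and restoring aromatic ring B. No stereocentre arises because the new sp3 carbon carries two methyl groups, and only the Z geometry of the methide alkene can close, the E isomer being returned through the reversible proton shift. The step needs oxygenation on ring B alone and at one carbon alone: the alkylated 4'-phenol is the only electron-rich free phenol, its other ortho carbon carries the prenyl group, and the 5-hydroxyl is hydrogen-bonded to the C4 carbonyl on an electron-poor ring whose O7 is capped. Because the oxidant is spent before the base is added, the oxidisable hydroxychromene 11 should never meet pentavalent iodine.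

Step 6
Reactants: 11 semilicoisoflavone B 7-O-methoxymethyl ether
Product: 12 semilicoisoflavone B
Conditions: HCl (1.25 M in MeOH), THF, 40 °C
Reagents that add atoms: none
Why: Acid-catalysed acetal cleavage (transacetalisation of the methoxymethyl ether with methanol) should free the 7-hydroxyl, since the acidic 7-phenol is a good leaving group from the protonated acetal and dilute anhydrous acid at mild temperature leaves the 2,2-dimethylchromene and the phenols intact.

**Compound list**

1 | genistein (5,7,4'-trihydroxyisoflavone) | O=c1c(-c2ccc(O)cc2)coc2cc(O)cc(O)c12 | starting material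
2 | chloromethyl methyl ether | COCCl | starting material
3 | genistein 7-O-methoxymethyl ether (5,4'-dihydroxy-7-(methoxymethoxy)isoflavone) | COCOc1cc(O)c2c(c1)occ(-c1ccc(O)cc1)c2=O | intermediate
4 | 3-chloro-3-methylbut-1-yne | CC(C)(Cl)C#C | starting material
5 | genistein 4'-O-(2-methylbut-3-yn-2-yl) 7-O-methoxymethyl ether | COCOc1cc(O)c2c(c1)occ(-c1ccc(OC(C)(C)C#C)cc1)c2=O | intermediate
6 | genistein 4'-O-(2-methylbut-3-en-2-yl) 7-O-methoxymethyl ether | COCOc1cc(O)c2c(c1)occ(-c1ccc(OC(C)(C)C=C)cc1)c2=O | intermediate
7 | ortho-dienone (not isolated; ring B as 4'-oxo-3'-prenylcyclohexa-1',5'-dienyl with sp3 C3'–H, racemic) | COCOc1cc(O)c2c(c1)occ(C1=CC(CC=C(C)C)C(=O)C=C1)c2=O | intermediate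
8 | isowighteone 7-O-methoxymethyl ether (5,4'-dihydroxy-7-(methoxymethoxy)-3'-prenylisoflavone) | COCOc1cc(O)c2c(c1)occ(-c1ccc(O)c(CC=C(C)C)c1)c2=O | intermediate
9 | ortho-quinone (not isolated; ring B oxidised to the 4',5'-dione, prenyl on C3', locants of 8) | COCOc1cc(O)c2c(c1)occ(C1=CC(=O)C(=O)C(CC=C(C)C)=C1)c2=O | intermediate
10 | vinyl ortho-quinone methide (not isolated; ring B as 5'-hydroxy-4'-oxo-3'-[(Z)-3-methylbut-2-enylidene]cyclohexa-1',5'-dienyl, locants of 8) | COCOc1cc(O)c2c(c1)occ(C1=C/C(=C/C=C(C)C)C(=O)C(O)=C1)c2=O | intermediate
11 | semilicoisoflavone B 7-O-methoxymethyl ether (5-hydroxy-3-(8-hydroxy-2,2-dimethyl-2H-chromen-6-yl)-7-(methoxymethoxy)chromen-4-one) | COCOc1cc(O)c2c(c1)occ(-c1cc(O)c3OC(C)(C)C=Cc3c1)c2=O | intermediate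
12 | semilicoisoflavone B (5,7-dihydroxy-3-(8-hydroxy-2,2-dimethyl-2H-chromen-6-yl)chromen-4-one; no stereocentre) | CC1(C)C=Cc2cc(-c3coc4cc(O)cc(O)c4c3=O)cc(O)c2O1 | target

**Step count**

Total steps: 6. Longest linear sequence: 6 steps, from genistein 1.

**Steps most likely to fail**

Step 5. The ortho-quinone may oligomerise or add nucleophiles before the proton shift takes place, and the electron-rich hydroxychromene may be oxidised further if oxidant or air remains once base is present. The fallback sets out from 8 and comes back at 11, and it separates the oxygenation from the ring closure. Compound 8 would be treated with IBX in DMF and ortho-quinone 9 reduced in the same flask with aqueous Na2S2O4, which should give the stable catechol 5'-prenylorobol 7-O-methoxymethyl ether F1. Its 4'-hydroxyl, the only one within reach of the alkene, would then be closed onto the prenyl group by selenoetherification with N-(phenylseleno)phthalimide and catalytic camphorsulfonic acid in CH2Cl2. This 6-endo attack at the tertiary carbon should give racemic 3''-(phenylselanyl)-3'',4''-dihydrosemilicoisoflavone B 7-O-methoxymethyl ether F2. Oxidation with H2O2 in THF at 0 °C should give the selenoxide of this chroman F3. Its syn-elimination can run only towards the benzylic CH2, since C2'' is quaternary, and should deliver 11.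

Step 4. The tertiary allyl group may be lost heterolytically, returning phenol 3 with release of isoprene, and on prolonged heating the ortho-prenylphenol may cyclise onto its own alkene to a chroman. The fallback sets out from 3 and comes back at 8, replacing steps 2 to 4. O-Allylation of 3 (allyl bromide, K2CO3, acetone, reflux) should give genistein 4'-O-allyl 7-O-methoxymethyl ether F4. The Claisen rearrangement of this parent allyl ether (PhNEt2, 190 °C), which has no easy fragmentation path, should give 3'-allylgenistein 7-O-methoxymethyl ether F5. Olefin cross-metathesis of F5 with excess 2-methylbut-2-ene and second-generation Grubbs catalyst, RuCl2(=CHPh)(PCy3)(H2IMes), in CH2Cl2 at 40 °C should convert the allyl into the prenyl group and give 8.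

Step 2. The tertiary chloride may lose HCl to the enyne faster than the sparingly soluble phenoxide is alkylated, so that conversion stalls. The fallback sets out from 3 and comes back at 6, so that step 3 is not needed. The tertiary allyl ether would be made directly by Tsuji–Trost allylic etherification with zerovalent palladium. The reagent tert-butyl 2-methylbut-3-en-2-yl carbonate F6 would be prepared from 2-methylbut-3-en-2-ol with n-BuLi and Boc2O in THF. With 3 and Pd(PPh3)4 in THF at 0 °C it should give 6, the phenoxide attacking the more substituted terminus of the 1,1-dimethylallyl palladium complex under kinetic control.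

Further compounds
F1 | step 5 | 5'-prenylorobol 7-O-methoxymethyl ether (3',4'-dihydroxy-5'-prenyl ring B) | COCOc1cc(O)c2c(c1)occ(-c1cc(O)c(O)c(CC=C(C)C)c1)c2=O
F2 | step 5 | racemic 3''-(phenylselanyl)-3'',4''-dihydrosemilicoisoflavone B 7-O-methoxymethyl ether | COCOc1cc(O)c2c(c1)occ(-c1cc(O)c3OC(C)(C)C([Se]c4ccccc4)Cc3c1)c2=O
F3 | step 5 | selenoxide of this chroman (not isolated, mixture of diastereomers) | COCOc1cc(O)c2c(c1)occ(-c1cc(O)c3OC(C)(C)C([Se](=O)c4ccccc4)Cc3c1)c2=O
F4 | step 4 | genistein 4'-O-allyl 7-O-methoxymethyl ether | COCOc1cc(O)c2c(c1)occ(-c1ccc(OCC=C)cc1)c2=O
F5 | step 4 | 3'-allylgenistein 7-O-methoxymethyl ether | COCOc1cc(O)c2c(c1)occ(-c1ccc(O)c(CC=C)c1)c2=O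
F6 | step 2 | tert-butyl 2-methylbut-3-en-2-yl carbonate | C=CC(C)(C)OC(=O)OC(C)(C)C
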